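**Retrosynthetic overview**

1. Target 22 ⇐ desilylation/deacetalisation of 21; 21 ⇐ cyclopropylcarbinol 16 + acid 19 by a ring-expanding acyloxylation (bicyclo[3.1.0]hexane → ring A; forms C8–O, puts C9 into the ring, leaves C10=CH2).
2. 16 ⇐ hydrindene allylic alcohol 15 (directed cyclopropanation); 15 ⇐ cyclopentene 14 (ring-closing metathesis closes ring B).
3. 14 ⇐ spiro vinyl epoxide 10 + stannyl acrylate 13 (anti 1,4-coupling sets C7); 10 ⇐ enone 9.
4. 9 ⇐ (S)-4-silyloxycyclopentenone 6 + vinyl + triflate 5 (three-component coupling sets C6 and C1).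
5. Ring order: cyclopentene (from 6) → ring B → cyclopropane → ring A by ring expansion.

Assumption: silyl ethers 1 and 6 and acetonide 17 are bought with their protecting groups in place; atom labels C1–C15 are cadinane labels (C1/C6 ring fusion, C4=C5 with C15 on C4, C7 acrylate carbon, C8 ester carbon, C9 ring CH2, C10 carries exocyclic C14).

**Route**

Step 1
Reactants: 1 tert-butyl[(2-bromoprop-2-en-1-yl)oxy]dimethylsilane; 2 oxirane
Product: 4 3-({[tert-butyl(dimethyl)silyl]oxy}methyl)but-3-en-1-ol, via vinyllithium 3 (not isolated)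
Conditions: t-BuLi (2.0 equiv), Et2O, −78 °C; then 2, −78 → 0 °C; aq NH4Cl
Reagents that add atoms: none
Why: Br–Li exchange gives vinyllithium 3, which opens oxirane at carbon (SN2 epoxide opening) to the homoallylic alcohol; no stereocenter is formed.

Step 2
Reactants: 4 3-({[tert-butyl(dimethyl)silyl]oxy}methyl)but-3-en-1-ol
Product: 5 3-({[tert-butyl(dimethyl)silyl]oxy}methyl)but-3-en-1-yl trifluoromethanesulfonate
Conditions: Tf2O, 2,6-lutidine, CH2Cl2, −78 °C; cold pentane filtration, used at once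
Reagents that add atoms: trifluoromethanesulfonic anhydride, O=S(=O)(OS(=O)(=O)C(F)(F)F)C(F)(F)F
Why: O-sulfonylation of a primary alcohol gives the alkyl triflate, the only simple electrophile fast enough to trap a conjugate-addition enolate at low temperature.

Step 3
Reactants: 6 (S)-4-{[tert-butyl(dimethyl)silyl]oxy}cyclopent-2-en-1-one; 5 triflate
Product: 9 (4R,5S)-5-[3-({[tert-butyl(dimethyl)silyl]oxy}methyl)but-3-en-1-yl]-4-ethenylcyclopent-2-en-1-one, via lithium enolate 7 (not isolated), via silyloxy ketone 8 (not isolated)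
Conditions: CH2=CHLi, Me2Zn, THF, −78 °C; then HMPA, 5, −78 → −30 °C; aq NH4Cl; crude 8, DBU, CH2Cl2, 0 °C, short
Reagents that add atoms: vinyllithium, [Li]C=C
Why: Noyori three-component coupling in which the vinylzincate adds 1,4 trans to the silyloxy group, the regiodefined enolate 7 is alkylated by the triflate trans to the new vinyl group, and DBU then eliminates silanol from 8 (E1cB), so both stereocenters of 9 (C6, C1) derive from the one stereocenter of 6.

Step 4
Reactants: 9 enone
Product: 10 (3R,6R,7S)-7-[3-({[tert-butyl(dimethyl)silyl]oxy}methyl)but-3-en-1-yl]-6-ethenyl-1-oxaspiro[2.4]hept-4-ene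
Conditions: Me3S+ I−, KN(SiMe3)2, THF, −10 °C; then 9, −10 → 0 °C
Reagents that add atoms: trimethylsulfonium iodide, C[S+](C)C.[I-]
Why: Corey–Chaykovsky epoxidation: the sulfonium ylide adds 1,2 to the enone carbonyl from the face anti to the adjacent C1 side chain, so the epoxide oxygen at C10 ends cis to that chain.

Step 5
Reactants: 11 prop-2-ynoic acid
Product: 12 tri(propan-2-yl)silyl prop-2-ynoate
Conditions: i-Pr3SiCl, Et3N, CH2Cl2, 0 °C
Reagents that add atoms: chlorotri(propan-2-yl)silane, CC(C)[Si](Cl)(C(C)C)C(C)C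
Why: O-silylation of the carboxylate gives a silyl ester that tolerates Lewis acid and is removed by fluoride at the end.

Step 6
Reactants: 12 tri(propan-2-yl)silyl prop-2-ynoate
Product: 13 tri(propan-2-yl)silyl 2-(tributylstannyl)prop-2-enoate
Conditions: Bu3SnH, Pd(PPh3)4 (2 mol %), THF, 0 °C
Reagents that add atoms: tributylstannane, CCCC[SnH](CCCC)CCCC
Why: Palladium-catalysed syn hydrostannation of a propiolate places tin on the α-carbon and gives the 1,1-disubstituted vinylstannane.

Step 7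
Reactants: 10 spiro vinyl epoxide; 13 stannyl acrylate
Product: 14 tri(propan-2-yl)silyl 2-[(1S,4S,5S)-4-[3-({[tert-butyl(dimethyl)silyl]oxy}methyl)but-3-en-1-yl]-5-ethenyl-3-(hydroxymethyl)cyclopent-2-en-1-yl]prop-2-enoate
Conditions: Pd2(dba)3 (2.5 mol %), P(2-furyl)3 (10 mol %), DMF/H2O (20:1), 23 °C
Reagents that add atoms: none
Why: Stille-type allylic coupling of a vinyl epoxide: zerovalent palladium ionises the oxirane anti to the C–O bond, the stannane transfers the acrylate unit to palladium, and reductive elimination at the less hindered allyl terminus gives net anti 1,4-addition, which sets C7 trans to the former epoxide oxygen and cis to the C6 vinyl group and frees the C14 alcohol.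

Step 8
Reactants: 14 cyclopentene triene
Product: 15 tri(propan-2-yl)silyl 2-[(1S,3aS,7aS)-6-({[tert-butyl(dimethyl)silyl]oxy}methyl)-3-(hydroxymethyl)-3a,4,5,7a-tetrahydro-1H-inden-1-yl]prop-2-enoate
Conditions: second-generation Grubbs catalyst (H2IMes)(PCy3)Cl2Ru=CHPh (5 mol %), 1,4-benzoquinone (10 mol %), CH2Cl2, 40 °C
Reagents that add atoms: none
Why: Ring-closing metathesis between the vinyl group and the 1,1-disubstituted alkene closes ring B as a trisubstituted cyclohexene, while the acrylate and the trisubstituted cyclopentene are inert; no stereocenter is formed and the trans ring fusion is carried over.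

Step 9
Reactants: 15 hydrindene allylic alcohol
Product: 16 cyclopropylcarbinol: 15 with a CH2 (C9) bridged across the former C8=C10 bond on the ring face opposite to the C7 acrylate substituent, C10 carrying CH2OH
Conditions: Et2Zn, CH2I2, CH2Cl2, −15 → 0 °C
Reagents that add atoms: diiodomethane, ICI
Why: Furukawa–Simmons–Smith cyclopropanation, accelerated by the zinc alkoxide and therefore selective for the allylic alcohol alkene; the methylene is delivered anti to the pseudoaxial C7 substituent, which sets C8 and C10.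

Step 10
Reactants: 17 (4R)-2,2-dimethyl-1,3-dioxolane-4-carbaldehyde
Product: 18 (4S)-4-ethynyl-2,2-dimethyl-1,3-dioxolane
Conditions: dimethyl (1-diazo-2-oxopropyl)phosphonate, K2CO3, MeOH, 0 → 23 °C
Reagents that add atoms: dimethyl (1-diazo-2-oxopropyl)phosphonate, CC(=O)C(=[N+]=[N-])P(=O)(OC)OC
Why: Ohira–Bestmann (Seyferth–Gilbert) homologation converts the aldehyde into the terminal alkyne without touching the stereocenter (the descriptor changes only through priorities).

Step 11
Reactants: 18 (4S)-4-ethynyl-2,2-dimethyl-1,3-dioxolane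
Product: 19 2-[(4S)-2,2-dimethyl-1,3-dioxolan-4-yl]prop-2-enoic acid
Conditions: CO2 (1 atm), NiCl2(dme) (10 mol %), neocuproine (12 mol %), Mn powder, i-PrOH, DMF, 60 °C; then cold 1 M HCl
Reagents that add atoms: carbon dioxide, O=C=O
Why: Nickel-catalysed Markovnikov hydrocarboxylation of a terminal alkyne places the carboxyl group on the internal carbon and gives the 2-substituted acrylic acid with the stereocenter untouched.

Step 12
Reactants: 16 cyclopropylcarbinol; 19 acrylic acid
Product: 21 tri(propan-2-yl)silyl 2-[(1R,2S,4aS,8aS)-7-({[tert-butyl(dimethyl)silyl]oxy}methyl)-2-({2-[(4S)-2,2-dimethyl-1,3-dioxolan-4-yl]prop-2-enoyl}oxy)-4-methylidene-1,2,3,4,4a,5,6,8a-octahydronaphthalen-1-yl]prop-2-enoate, via trichloroacetimidate 20 (not isolated)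
Conditions: Cl3CCN, DBU (5 mol %), CH2Cl2, 0 °C; then 19 (1.5 equiv), 4 Å MS, BF3·OEt2 (20 mol %), −40 → 0 °C
Reagents that add atoms: none
Why: Proposed new method: ring-expanding, stereoinvertive acyloxylation of a (bicyclo[3.1.0]hexan-1-yl)methyl trichloroacetimidate by a complex carboxylic acid; ionisation at C14 gives a cyclopropylcarbinyl (bicyclobutonium) cation whose C8–C10 bond carries the charge to the secondary, strain-free C8, the carboxylate opens it at C8 anti to the breaking bond (inversion, so the ester oxygen ends on the face that carried the cyclopropane CH2, axial and trans to the C7 substituent) while C10=C14 becomes the exocyclic methylene and the five-membered ring becomes ring A, and kinetically formed cyclopropylmethyl or bridgehead cyclobutyl esters should re-ionise under BF3 and funnel to the unstrained homoallylic ester; the closest known reaction types are the cyclosteroid-to-homoallyl ester rearrangement, stereoinvertive substitution of cyclopropylcarbinols at the ring carbon and the solvolytic ring enlargement of bicyclo[n.1.0]alk-1-ylmethyl sulfonates.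

Step 13
Reactants: 21 protected ester
Product: 22 2-[(1R,2S,4aS,8aS)-2-{[(3S)-3,4-dihydroxy-2-methylidenebutanoyl]oxy}-7-(hydroxymethyl)-4-methylidene-1,2,3,4,4a,5,6,8a-octahydronaphthalen-1-yl]prop-2-enoic acid
Conditions: 48% aq HF, MeCN, 0 → 23 °C
Reagents that add atoms: none
Why: Global deprotection: aqueous HF cleaves the silyl ester, the primary silyl ether and the terminal acetonide, and leaves both acrylate esters, the exocyclic methylene and all stereocenters untouched.

**Compound list**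

1 | tert-butyl[(2-bromoprop-2-en-1-yl)oxy]dimethylsilane | C=C(Br)CO[Si](C)(C)C(C)(C)C | starting material
2 | oxirane | C1CO1 | starting material
3 | [3-({[tert-butyl(dimethyl)silyl]oxy})prop-1-en-2-yl]lithium | [Li]C(=C)CO[Si](C)(C)C(C)(C)C | intermediate
4 | 3-({[tert-butyl(dimethyl)silyl]oxy}methyl)but-3-en-1-ol | OCCC(=C)CO[Si](C)(C)C(C)(C)C | intermediate
5 | 3-({[tert-butyl(dimethyl)silyl]oxy}methyl)but-3-en-1-yl trifluoromethanesulfonate | FC(F)(F)S(=O)(=O)OCCC(=C)CO[Si](C)(C)C(C)(C)C | intermediate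
6 | (S)-4-{[tert-butyl(dimethyl)silyl]oxy}cyclopent-2-en-1-one | O=C1C=C[C@@H](O[Si](C)(C)C(C)(C)C)C1 | starting material
7 | lithium (3S,4S)-4-{[tert-butyl(dimethyl)silyl]oxy}-3-ethenylcyclopent-1-en-1-olate (as its Me2Zn complex) | [Li+].[O-]C1=C[C@H](C=C)[C@@H](O[Si](C)(C)C(C)(C)C)C1 | intermediate
8 | (2S,3S,4S)-4-{[tert-butyl(dimethyl)silyl]oxy}-2-[3-({[tert-butyl(dimethyl)silyl]oxy}methyl)but-3-en-1-yl]-3-ethenylcyclopentan-1-one | O=C1C[C@H](O[Si](C)(C)C(C)(C)C)[C@@H](C=C)[C@@H]1CCC(=C)CO[Si](C)(C)C(C)(C)C | intermediate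
9 | (4R,5S)-5-[3-({[tert-butyl(dimethyl)silyl]oxy}methyl)but-3-en-1-yl]-4-ethenylcyclopent-2-en-1-one | O=C1C=C[C@@H](C=C)[C@@H]1CCC(=C)CO[Si](C)(C)C(C)(C)C | intermediate
10 | (3R,6R,7S)-7-[3-({[tert-butyl(dimethyl)silyl]oxy}methyl)but-3-en-1-yl]-6-ethenyl-1-oxaspiro[2.4]hept-4-ene | C1O[C@@]12C=C[C@@H](C=C)[C@@H]2CCC(=C)CO[Si](C)(C)C(C)(C)C | intermediate
11 | prop-2-ynoic acid | C#CC(=O)O | starting material
12 | tri(propan-2-yl)silyl prop-2-ynoate | C#CC(=O)O[Si](C(C)C)(C(C)C)C(C)C | intermediate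
13 | tri(propan-2-yl)silyl 2-(tributylstannyl)prop-2-enoate | C=C([Sn](CCCC)(CCCC)CCCC)C(=O)O[Si](C(C)C)(C(C)C)C(C)C | intermediate
14 | tri(propan-2-yl)silyl 2-[(1S,4S,5S)-4-[3-({[tert-butyl(dimethyl)silyl]oxy}methyl)but-3-en-1-yl]-5-ethenyl-3-(hydroxymethyl)cyclopent-2-en-1-yl]prop-2-enoate | C=C(C(=O)O[Si](C(C)C)(C(C)C)C(C)C)[C@@H]1C=C(CO)[C@@H](CCC(=C)CO[Si](C)(C)C(C)(C)C)[C@@H]1C=C | intermediate
15 | tri(propan-2-yl)silyl 2-[(1S,3aS,7aS)-6-({[tert-butyl(dimethyl)silyl]oxy}methyl)-3-(hydroxymethyl)-3a,4,5,7a-tetrahydro-1H-inden-1-yl]prop-2-enoate | C=C(C(=O)O[Si](C(C)C)(C(C)C)C(C)C)[C@H]1[C@H]2C=C(CO[Si](C)(C)C(C)(C)C)CC[C@@H]2C(CO)=C1 | intermediate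
16 | cyclopropylcarbinol (15 with CH2 bridged across C8=C10 anti to the C7 substituent; C10 bears CH2OH) | C=C(C(=O)O[Si](C(C)C)(C(C)C)C(C)C)[C@H]1[C@H]2C=C(CO[Si](C)(C)C(C)(C)C)CC[C@@H]2[C@]3(CO)C[C@H]13 | intermediate
17 | (4R)-2,2-dimethyl-1,3-dioxolane-4-carbaldehyde | O=C[C@H]1COC(C)(C)O1 | starting material
18 | (4S)-4-ethynyl-2,2-dimethyl-1,3-dioxolane | C#C[C@H]1COC(C)(C)O1 | intermediate
19 | 2-[(4S)-2,2-dimethyl-1,3-dioxolan-4-yl]prop-2-enoic acid | C=C(C(=O)O)[C@H]1COC(C)(C)O1 | intermediate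
20 | 2,2,2-trichloroacetimidate of 16 (on the C14 oxygen) | C=C(C(=O)O[Si](C(C)C)(C(C)C)C(C)C)[C@H]1[C@H]2C=C(CO[Si](C)(C)C(C)(C)C)CC[C@@H]2[C@]3(COC(=N)C(Cl)(Cl)Cl)C[C@H]13 | intermediate
21 | tri(propan-2-yl)silyl 2-[(1R,2S,4aS,8aS)-7-({[tert-butyl(dimethyl)silyl]oxy}methyl)-2-({2-[(4S)-2,2-dimethyl-1,3-dioxolan-4-yl]prop-2-enoyl}oxy)-4-methylidene-1,2,3,4,4a,5,6,8a-octahydronaphthalen-1-yl]prop-2-enoate | C=C(C(=O)O[Si](C(C)C)(C(C)C)C(C)C)[C@H]1[C@H]2C=C(CO[Si](C)(C)C(C)(C)C)CC[C@@H]2C(=C)C[C@@H]1OC(=O)C(=C)[C@H]1COC(C)(C)O1 | intermediate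
22 | 2-[(1R,2S,4aS,8aS)-2-{[(3S)-3,4-dihydroxy-2-methylidenebutanoyl]oxy}-7-(hydroxymethyl)-4-methylidene-1,2,3,4,4a,5,6,8a-octahydronaphthalen-1-yl]prop-2-enoic acid | C=C(C(=O)O)[C@H]1[C@H]2C=C(CO)CC[C@@H]2C(=C)C[C@@H]1OC(=O)C(=C)[C@H](O)CO | target

**Step count**

Total: 13 steps. Longest linear sequence: 9 steps (1, 2, 3, 4, 7, 8, 9, 12, 13).

**Steps most likely to fail**

Step 12 (the new step). The cation may be trapped first as the bridgehead cyclobutyl or the primary cyclopropylmethyl ester, or at C9 instead of C8. It may also lose the C7 proton to give a dienoate, or collapse to the N-alkyl trichloroacetamide. The acetonide and the new exocyclic alkene must survive the Lewis acid. The fallback uses known chemistry, sets out from 16 and comes back at 22. Acid hydrolysis of the cyclopropylcarbinol (catalytic HClO4, aqueous dioxane) under the conditions of the classical cyclosteroid-to-homoallylic-alcohol rearrangement opens the ring to the axial C8 alcohol. It also removes both silyl groups, giving 2-[(1R,2S,4aS,8aS)-2-hydroxy-7-(hydroxymethyl)-4-methylidene-1,2,3,4,4a,5,6,8a-octahydronaphthalen-1-yl]prop-2-enoic acid F8. t-BuMe2SiCl and imidazole then silylate the carboxyl and the primary allylic hydroxyl, but not the hindered axial secondary one, to give the silyl ester silyl ether F9. Yamaguchi esterification of F9 with 19 (2,4,6-trichlorobenzoyl chloride, Et3N, DMAP, toluene) gives the ester F10. The aqueous HF of step 13 turns F10 into 22.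

Step 3. The homoallylic triflate can decompose through participation of the silyl ether or the alkene. The enolate can equilibrate and lose silanolate before alkylation. DBU can move the enone into conjugation with the vinyl group. The fallback sets out from 6 and 4 and comes back at 8. Iodination of 6 (I2, pyridine, CH2Cl2) gives (S)-4-{[tert-butyl(dimethyl)silyl]oxy}-2-iodocyclopent-2-en-1-one F1. Alcohol 4 is converted (I2, PPh3, imidazole) into tert-butyl[(4-iodo-2-methylidenebutyl)oxy]dimethylsilane F2 and then, with zinc dust and LiCl in THF, into the alkylzinc iodide F3. Negishi coupling of F3 with F1 (Pd2(dba)3, SPhos, THF) gives the 2-alkyl enone (S)-4-{[tert-butyl(dimethyl)silyl]oxy}-2-[3-({[tert-butyl(dimethyl)silyl]oxy}methyl)but-3-en-1-yl]cyclopent-2-en-1-one F4. Conjugate addition of a vinyl cuprate (CH2=CHMgBr, CuI, Me3SiCl, THF, −78 °C) trans to the silyloxy group, followed by protonation, gives 8. The DBU elimination of step 3 then follows.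

Step 4. The configuration at C7 depends on the facial selectivity of the small ylide, and the basic ylide may enolise or isomerise 9. The fallback sets out from 9 and comes back at 10. (Isopropoxydimethylsilyl)methylmagnesium chloride with CeCl3 (THF, −78 °C) is bulky and barely basic, and adds 1,2 anti to the C1 side chain. This gives the tertiary allylic alcohol 1-{[dimethyl(propan-2-yloxy)silyl]methyl}-5-[3-({[tert-butyl(dimethyl)silyl]oxy}methyl)but-3-en-1-yl]-4-ethenylcyclopent-2-en-1-ol F5 (hydroxyl cis to the C1 side chain). Tamao oxidation (H2O2, KF, KHCO3, THF/MeOH) gives the diol F6. TsCl, Et3N and DMAP sulfonylate only the primary hydroxyl to give the monotosylate F7. K2CO3 in MeOH closes F7 to 10.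

**Further compounds**

F1 | step 3 | (S)-4-{[tert-butyl(dimethyl)silyl]oxy}-2-iodocyclopent-2-en-1-one | O=C1C(I)=C[C@@H](O[Si](C)(C)C(C)(C)C)C1
F2 | step 3 | tert-butyl[(4-iodo-2-methylidenebutyl)oxy]dimethylsilane | ICCC(=C)CO[Si](C)(C)C(C)(C)C
F3 | step 3 | [3-({[tert-butyl(dimethyl)silyl]oxy}methyl)but-3-en-1-yl]zinc iodide | I[Zn]CCC(=C)CO[Si](C)(C)C(C)(C)C
F4 | step 3 | (S)-4-{[tert-butyl(dimethyl)silyl]oxy}-2-[3-({[tert-butyl(dimethyl)silyl]oxy}methyl)but-3-en-1-yl]cyclopent-2-en-1-one | O=C1C(CCC(=C)CO[Si](C)(C)C(C)(C)C)=C[C@@H](O[Si](C)(C)C(C)(C)C)C1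
F5 | step 4 | 1-{[dimethyl(propan-2-yloxy)silyl]methyl}-5-[3-({[tert-butyl(dimethyl)silyl]oxy}methyl)but-3-en-1-yl]-4-ethenylcyclopent-2-en-1-ol (OH cis to the C1 side chain) | O[C@]1(C[Si](C)(C)OC(C)C)C=C[C@@H](C=C)[C@@H]1CCC(=C)CO[Si](C)(C)C(C)(C)C
F6 | step 4 | 5-[3-({[tert-butyl(dimethyl)silyl]oxy}methyl)but-3-en-1-yl]-4-ethenyl-1-(hydroxymethyl)cyclopent-2-en-1-ol | O[C@]1(CO)C=C[C@@H](C=C)[C@@H]1CCC(=C)CO[Si](C)(C)C(C)(C)C
F7 | step 4 | primary 4-methylbenzenesulfonate of F6 | O[C@]1(COS(=O)(=O)c2ccc(C)cc2)C=C[C@@H](C=C)[C@@H]1CCC(=C)CO[Si](C)(C)C(C)(C)C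
F8 | step 12 | 2-[(1R,2S,4aS,8aS)-2-hydroxy-7-(hydroxymethyl)-4-methylidene-1,2,3,4,4a,5,6,8a-octahydronaphthalen-1-yl]prop-2-enoic acid | C=C(C(=O)O)[C@H]1[C@H]2C=C(CO)CC[C@@H]2C(=C)C[C@@H]1O
F9 | step 12 | tert-butyl(dimethyl)silyl ester and C15 tert-butyl(dimethyl)silyl ether of F8 | C=C(C(=O)O[Si](C)(C)C(C)(C)C)[C@H]1[C@H]2C=C(CO[Si](C)(C)C(C)(C)C)CC[C@@H]2C(=C)C[C@@H]1O
F10 | step 12 | C8 ester of F9 with acid 19 | C=C(C(=O)O[Si](C)(C)C(C)(C)C)[C@H]1[C@H]2C=C(CO[Si](C)(C)C(C)(C)C)CC[C@@H]2C(=C)C[C@@H]1OC(=O)C(=C)[C@H]1COC(C)(C)O1
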